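Kazinol N is disconnected at the C8–O and O1–C2 bonds of its 2H-chromene (chromene numbering for ring B and the pyran). Because O1 on C8a and the hydroxyl on C8 are neighbours and C4a carries the C4=C3–C2Me2 unit, the chromenol is an isomer of a C8/C8a ortho-quinone bearing a prenyl group on C4a. One operation therefore oxygenates C8 of a monophenol with IBX, moves a proton from the C4a prenyl CH2 to oxygen to give a vinyl ortho-quinone methide, and closes the pyran by oxa-6π electrocyclisation. The precursor is a 2,3-diprenyl-4-(3-arylpropyl)phenol with ring A as its TIPS ether, made by B-alkyl Suzuki coupling of two bromophenol-derived fragments.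

Key step: step 8

Remark on the chemistry: all ring B intermediates are numbered as chromenes (O1, C2, C3, C4, C4a, C5, C6, C7, C8, C8a), the phenol carbon of the precursor being C8a; the target has no stereocentre, so only the exocyclic alkene geometry of transient 14 matters.

Step 1
Reactants: 1 4-bromo-3-methoxyphenol
Product: 2 (4-bromo-3-methoxyphenoxy)tri(propan-2-yl)silane
Conditions: TIPSCl, imidazole, DMF, rt
Reagents that add atoms: chlorotri(propan-2-yl)silane (TIPSCl), CC(C)[Si](Cl)(C(C)C)C(C)C
Why: Imidazole-promoted O-silylation of the phenol (silyl ether protection) should be clean, and the bulky TIPS ether is chosen to survive the later aqueous base, hydride, oxidant and amine.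

Step 2
Reactants: 2 (4-bromo-3-methoxyphenoxy)tri(propan-2-yl)silane; 3 allylboronic acid pinacol ester
Product: 4 [3-methoxy-4-(prop-2-enyl)phenoxy]tri(propan-2-yl)silane
Conditions: Pd(PPh3)4 (5 mol%), CsF, THF, 65 °C
Reagents that add atoms: none
Why: Suzuki–Miyaura coupling of the aryl bromide with the allylboronate under anhydrous fluoride activation should give the allylarene, the unsubstituted allyl group making α and γ transfer equivalent and the mild medium limiting migration of the alkene into conjugation.

Step 3
Reactants: 5 4-bromo-2,3-dimethylphenol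
Product: 6 4-bromo-2,3-dimethylphenyl 2,2-dimethylpropanoate
Conditions: PivCl, Et3N, DMAP (cat.), CH2Cl2, 0 °C → rt
Reagents that add atoms: pivaloyl chloride, CC(C)(C)C(=O)Cl
Why: DMAP-catalysed O-acylation gives an aryl pivalate that deactivates the ring toward electrophilic bromination, is shielded against the Grignard reagent and can later be removed without acid.

Step 4
Reactants: 6 4-bromo-2,3-dimethylphenyl 2,2-dimethylpropanoate
Product: 7 4-bromo-2,3-bis(bromomethyl)phenyl 2,2-dimethylpropanoate
Conditions: NBS (2.1 equiv), AIBN (cat.), PhCF3, 85 °C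
Reagents that add atoms: N-bromosuccinimide, O=C1CCC(=O)N1Br
Why: Wohl–Ziegler radical bromination should take one hydrogen from each benzylic methyl group, since the ester- and bromine-deactivated ring resists nuclear bromination and the first bromine on a carbon slows a second substitution there.

Step 5
Reactants: 7 4-bromo-2,3-bis(bromomethyl)phenyl 2,2-dimethylpropanoate; 8 2-methylprop-1-enylmagnesium bromide
Product: 9 4-bromo-2,3-bis(3-methylbut-2-enyl)phenyl 2,2-dimethylpropanoate
Conditions: 8 (2.4 equiv), CuI (10 mol%), THF, −30 → 0 °C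
Reagents that add atoms: none
Why: Copper-catalysed sp3–sp2 cross-coupling of benzylic bromides with an alkenyl Grignard reagent (Kochi-type coupling) should replace both bromides and create the two prenyl groups, the organocopper species reacting with benzylic C–Br far faster than with the hindered pivalate or the aryl bromide at low temperature.

Step 6
Reactants: 4 [3-methoxy-4-(prop-2-enyl)phenoxy]tri(propan-2-yl)silane; 9 4-bromo-2,3-bis(3-methylbut-2-enyl)phenyl 2,2-dimethylpropanoate
Product: 11 4-{3-[2-methoxy-4-(triisopropylsilyloxy)phenyl]propyl}-2,3-bis(3-methylbut-2-enyl)phenyl 2,2-dimethylpropanoate, via B-alkyl-9-BBN adduct 10 (not isolated)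
Conditions: 4 (1.3 equiv), 9-BBN, THF, 0 °C → rt; then aq. K3PO4, 9, PdCl2(dppf) (5 mol%), DMF, 60 °C
Reagents that add atoms: none
Why: Anti-Markovnikov hydroboration of the terminal alkene followed by B-alkyl Suzuki–Miyaura coupling should form the aryl–CH2 bond, the wide-bite-angle dppf ligand favouring reductive elimination over β-hydride elimination and the prenyl alkenes of 9 being spared because hydroboration is finished and quenched by the aqueous base before 9 is added.

Step 7
Reactants: 11 4-{3-[2-methoxy-4-(triisopropylsilyloxy)phenyl]propyl}-2,3-bis(3-methylbut-2-enyl)phenyl 2,2-dimethylpropanoate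
Product: 12 4-{3-[2-methoxy-4-(triisopropylsilyloxy)phenyl]propyl}-2,3-bis(3-methylbut-2-enyl)phenol
Conditions: i-Bu2AlH (2.5 equiv), CH2Cl2, −78 °C; aq. potassium sodium tartrate
Reagents that add atoms: none
Why: Reductive cleavage of the aryl ester by the aluminium hydride should free the phenol at low temperature without acid or protic base, so that the ortho-prenylphenol does not cyclise to a chroman and the ring A silyl ether is kept.

Step 8
Reactants: 12 4-{3-[2-methoxy-4-(triisopropylsilyloxy)phenyl]propyl}-2,3-bis(3-methylbut-2-enyl)phenol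
Product: 15 6-{3-[2-methoxy-4-(triisopropylsilyloxy)phenyl]propyl}-2,2-dimethyl-5-(3-methylbut-2-enyl)-2H-chromen-8-ol, via ortho-quinone 13 (not isolated), via vinyl ortho-quinone methide 14 (not isolated)
Conditions: IBX (1.05 equiv), DMF, 0 °C → rt; then Et3N (3 equiv), argon, rt
Reagents that add atoms: 2-iodoxybenzoic acid (IBX), O=C1OI(=O)(O)c2ccccc12
Why: Proposed new method: the phenol of 12 binds pentavalent iodine of IBX, oxygen is delivered within the complex to the only unsubstituted ortho carbon (C8) and the resulting trivalent iodine catecholate collapses to ortho-quinone 13 and 2-iodobenzoic acid, after which Et3N removes a proton from the CH2 of the C4a prenyl group (doubly allylic and conjugated to the C8 carbonyl through C4a=C5–C6=C7) and O-protonation gives the 8-hydroxy vinyl ortho-quinone methide 14. Compound 14 then closes the pyran by a thermal oxa-6π electrocyclisation that forms O1–C2 in a six-membered ring and restores the aromaticity of ring B. The closest known reaction types are the IBX ortho-oxygenation of phenols to ortho-quinones and the amine-induced isomerisation of prenylated para-quinones to 2,2-dimethylchromenols through ortho-quinone methides, whose merger on an ortho-quinone in one flask is the unproven element. No stereocentre arises because C2 bears two methyl groups, and the exocyclic alkene of 14 should prefer the Z geometry needed for closure since the other isomer pushes the vinyl group against the C5 prenyl group. The step needs site selectivity in the oxygenation, secured by C8 being the sole free ortho position, and discrimination of the two quinone oxygens, secured because only the C8a carbonyl gains a conjugated alkylidene that can cyclise, while the para-quinone methides open to the C5 prenyl group and the C6 chain lack a ring-closing partner and can return to 13. Base is added only when the oxidant is spent, so that phenol 15 is not oxidised again, and water and other nucleophiles are kept out so that no quinone methide is trapped.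

Step 9
Reactants: 15 6-{3-[2-methoxy-4-(triisopropylsilyloxy)phenyl]propyl}-2,2-dimethyl-5-(3-methylbut-2-enyl)-2H-chromen-8-ol
Product: 16 Kazinol N, 6-[3-(4-hydroxy-2-methoxyphenyl)propyl]-2,2-dimethyl-5-(3-methylbut-2-enyl)-2H-chromen-8-ol
Conditions: Bu4NF, AcOH, THF, 0 °C
Reagents that add atoms: none
Why: Fluoride-induced cleavage of the aryl silyl ether, buffered with acetic acid so that the electron-rich chromenol is not held as an air-sensitive phenoxide, should release the target.

Compound list
1 | 4-bromo-3-methoxyphenol | COc1cc(O)ccc1Br | starting material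
2 | (4-bromo-3-methoxyphenoxy)tri(propan-2-yl)silane | COc1cc(O[Si](C(C)C)(C(C)C)C(C)C)ccc1Br | intermediate
3 | allylboronic acid pinacol ester | C=CCB1OC(C)(C)C(C)(C)O1 | starting material
4 | [3-methoxy-4-(prop-2-enyl)phenoxy]tri(propan-2-yl)silane | C=CCc1ccc(O[Si](C(C)C)(C(C)C)C(C)C)cc1OC | intermediate
5 | 4-bromo-2,3-dimethylphenol | Cc1c(O)ccc(Br)c1C | starting material
6 | 4-bromo-2,3-dimethylphenyl 2,2-dimethylpropanoate | Cc1c(OC(=O)C(C)(C)C)ccc(Br)c1C | intermediate
7 | 4-bromo-2,3-bis(bromomethyl)phenyl 2,2-dimethylpropanoate | BrCc1c(OC(=O)C(C)(C)C)ccc(Br)c1CBr | intermediate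
8 | 2-methylprop-1-enylmagnesium bromide | CC(C)=C[Mg]Br | starting material
9 | 4-bromo-2,3-bis(3-methylbut-2-enyl)phenyl 2,2-dimethylpropanoate | CC(C)=CCc1c(OC(=O)C(C)(C)C)ccc(Br)c1CC=C(C)C | intermediate
10 | 9-{3-[2-methoxy-4-(triisopropylsilyloxy)phenyl]propyl}-9-borabicyclo[3.3.1]nonane (not isolated) | COc1cc(O[Si](C(C)C)(C(C)C)C(C)C)ccc1CCCB1C2CCCC1CCC2 | intermediate
11 | 4-{3-[2-methoxy-4-(triisopropylsilyloxy)phenyl]propyl}-2,3-bis(3-methylbut-2-enyl)phenyl 2,2-dimethylpropanoate | COc1cc(O[Si](C(C)C)(C(C)C)C(C)C)ccc1CCCc1ccc(OC(=O)C(C)(C)C)c(CC=C(C)C)c1CC=C(C)C | intermediate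
12 | 4-{3-[2-methoxy-4-(triisopropylsilyloxy)phenyl]propyl}-2,3-bis(3-methylbut-2-enyl)phenol | COc1cc(O[Si](C(C)C)(C(C)C)C(C)C)ccc1CCCc1ccc(O)c(CC=C(C)C)c1CC=C(C)C | intermediate
13 | 5-{3-[2-methoxy-4-(triisopropylsilyloxy)phenyl]propyl}-3,4-bis(3-methylbut-2-enyl)cyclohexa-3,5-diene-1,2-dione (not isolated) | COc1cc(O[Si](C(C)C)(C(C)C)C(C)C)ccc1CCCC1=CC(=O)C(=O)C(CC=C(C)C)=C1CC=C(C)C | intermediate
14 | (6Z)-2-hydroxy-4-{3-[2-methoxy-4-(triisopropylsilyloxy)phenyl]propyl}-5-(3-methylbut-2-enyl)-6-(3-methylbut-2-enylidene)cyclohexa-2,4-dien-1-one (not isolated) | COc1cc(O[Si](C(C)C)(C(C)C)C(C)C)ccc1CCCC1=C(CC=C(C)C)/C(=C/C=C(C)C)C(=O)C(O)=C1 | intermediate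
15 | 6-{3-[2-methoxy-4-(triisopropylsilyloxy)phenyl]propyl}-2,2-dimethyl-5-(3-methylbut-2-enyl)-2H-chromen-8-ol | COc1cc(O[Si](C(C)C)(C(C)C)C(C)C)ccc1CCCc1cc(O)c2OC(C)(C)C=Cc2c1CC=C(C)C | intermediate
16 | Kazinol N | COc1cc(O)ccc1CCCc1cc(O)c2c(c1CC=C(C)C)C=CC(C)(C)O2 | target

Total step count: 9. Longest linear sequence: 7 steps (steps 3 to 9, from 5).

Steps most likely to fail

Step 8 (Proposed new method). Possible failures:
- oxygen transfer to the prenyl-bearing ortho carbon instead of C8;
- proton loss at the C5 prenyl or C6 chain CH2, followed by irreversible rearomatisation to a side-chain-unsaturated catechol or capture by a nucleophile;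
- self-condensation of the ortho-quinone;
- re-oxidation of the product phenol by leftover oxidant.

The fallback sets out from 12 and rejoins the route at 16, using only established reaction types. IBX oxidation in DMF is followed in the same flask by reduction with aqueous Na2S2O4, which should give the catechol 5-{3-[2-methoxy-4-(triisopropylsilyloxy)phenyl]propyl}-3,4-bis(3-methylbut-2-enyl)benzene-1,2-diol F1. The less hindered hydroxyl (the new one, on the carbon next to C–H) is silylated with TIPSCl and imidazole at 0 °C to give the mono-protected catechol 4-{3-[2-methoxy-4-(triisopropylsilyloxy)phenyl]propyl}-2,3-bis(3-methylbut-2-enyl)-6-(triisopropylsilyloxy)phenol F2. DDQ in toluene then effects the familiar dehydrogenative cyclisation of an ortho-prenylphenol to a 2,2-dimethylchromene, giving the 8-silyloxychromene F3. Bu4NF with AcOH in THF removes both silyl groups to give 16.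

Step 5. Possible failures:
- attack of the Grignard reagent on the pivalate;
- halogen–magnesium exchange with Wurtz-type homocoupling or loss of the vicinal dibromide as an ortho-quinodimethane;
- stalling after the first coupling.

The fallback sets out from 7 and returns at 9. The Grignard reagent is replaced by 2-methylprop-1-enylboronic acid pinacol ester in a palladium-catalysed sp3–sp2 Suzuki–Miyaura coupling (Pd(PPh3)4, Cs2CO3, THF/H2O 10:1, 60 °C). Benzylic C–Br bonds add to zerovalent palladium faster than the hindered, electron-rich aryl C–Br bond, and the neutral boronate cannot attack the ester. No new intermediate is formed.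

Step 6. Possible failures:
- slow oxidative addition at the ortho-substituted, electron-rich aryl bromide, so that protodeboronation or β-hydride elimination consumes the alkylborane;
- partial hydrolysis of the pivalate (harmless, as step 7 removes it).

The fallback sets out from 4 and returns at 11 by a Negishi coupling. Hydroboration of 4 with 9-BBN and oxidation with NaBO3 in THF/H2O should give the primary alcohol 3-[2-methoxy-4-(triisopropylsilyloxy)phenyl]propan-1-ol F4. I2, PPh3 and imidazole in CH2Cl2 convert it into the iodide [4-(3-iodopropyl)-3-methoxyphenoxy]tri(propan-2-yl)silane F5. Zinc dust with LiCl in THF gives the alkylzinc iodide {3-[2-methoxy-4-(triisopropylsilyloxy)phenyl]propyl}zinc iodide F6, which is coupled with 9 using Pd(OAc)2 and SPhos in THF at rt to 50 °C; the ester tolerates the organozinc.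

Further compounds
F1 | step 8 | 5-{3-[2-methoxy-4-(triisopropylsilyloxy)phenyl]propyl}-3,4-bis(3-methylbut-2-enyl)benzene-1,2-diol | COc1cc(O[Si](C(C)C)(C(C)C)C(C)C)ccc1CCCc1cc(O)c(O)c(CC=C(C)C)c1CC=C(C)C
F2 | step 8 | 4-{3-[2-methoxy-4-(triisopropylsilyloxy)phenyl]propyl}-2,3-bis(3-methylbut-2-enyl)-6-(triisopropylsilyloxy)phenol | COc1cc(O[Si](C(C)C)(C(C)C)C(C)C)ccc1CCCc1cc(O[Si](C(C)C)(C(C)C)C(C)C)c(O)c(CC=C(C)C)c1CC=C(C)C
F3 | step 8 | {[6-{3-[2-methoxy-4-(triisopropylsilyloxy)phenyl]propyl}-2,2-dimethyl-5-(3-methylbut-2-enyl)-2H-chromen-8-yl]oxy}tri(propan-2-yl)silane | COc1cc(O[Si](C(C)C)(C(C)C)C(C)C)ccc1CCCc1cc(O[Si](C(C)C)(C(C)C)C(C)C)c2OC(C)(C)C=Cc2c1CC=C(C)C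
F0 | step 5 | none | none
F4 | step 6 | 3-[2-methoxy-4-(triisopropylsilyloxy)phenyl]propan-1-ol | COc1cc(O[Si](C(C)C)(C(C)C)C(C)C)ccc1CCCO
F5 | step 6 | [4-(3-iodopropyl)-3-methoxyphenoxy]tri(propan-2-yl)silane | COc1cc(O[Si](C(C)C)(C(C)C)C(C)C)ccc1CCCI
F6 | step 6 | {3-[2-methoxy-4-(triisopropylsilyloxy)phenyl]propyl}zinc iodide | COc1cc(O[Si](C(C)C)(C(C)C)C(C)C)ccc1CCC[Zn]I
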